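**Retrosyn­thetic overview**
- The C2–aryl bond is cut last: the C ring is treated as a glycosyl-type donor, (3S)-2-bromochroman-3-yl pivalate, and the B ring as a bis[3,4-bis(silyloxy)phenyl]zinc.
- Enabling feature: C2 of the dihydropyran (C) ring is bonded to the ring oxygen O1 and flanked by the oxygen-bearing C3. Ionisation therefore gives an O1=C2 oxocarbenium that the C3 pivalate carbonyl bridges as a temporary cis-fused 1,3-dioxolan-2-ylium, and aryl attack at C2 anti to this bridge gives the 2,3-trans (2R,3S) array.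
- The C3–O stereocentre comes from D-proline-catalysed α-aminoxylation of the chroman-2-ol (the ring tautomer of the 3-arylpropanal).
- The C ring (O1–C2 hemiacetal) is closed after a two-carbon Wittig homologation and conjugate reduction of a salicylaldehyde; the prenyl group is placed ortho to O1 by Claisen rearrangement of the aryl 1,1-dimethylallyl ether.
- Ring order: A ring bought, C ring closed in step 5, B ring (bought) attached in step 9, then pivalate and silyl ethers removed.

Key step: step 9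

Assumption: the hemiacetal carbon C2 of 7–10 and 15 is an uncontrolled epimer mixture and is drawn undefined, because it is erased at the oxocarbenium stage of step 9.

**Route**

Step 1
Reactants: 1 2,4,6-trihydroxybenzaldehyde
Product: 2 2-hydroxy-4,6-bis(triisopropylsilyloxy)benzaldehyde
Conditions: TIPSCl (2.1 equiv), imidazole, DMF, 0 °C to rt
Reagents that add atoms: chlorotriisopropylsilane, CC(C)[Si](Cl)(C(C)C)C(C)C
Why: Selective phenol silylation; the para OH and one of the two equivalent ortho OH groups should react while the remaining ortho OH stays free because it is hydrogen-bonded to the aldehyde.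

Step 2
Reactants: 2 2-hydroxy-4,6-bis(triisopropylsilyloxy)benzaldehyde
Product: 3 2-[(2-methylbut-3-yn-2-yl)oxy]-4,6-bis(triisopropylsilyloxy)benzaldehyde
Conditions: 3-chloro-3-methylbut-1-yne, DBU, CuCl2 (cat.), MeCN, 0 °C
Reagents that add atoms: 3-chloro-3-methylbut-1-yne, C#CC(C)(C)Cl
Why: Copper-catalysed propargylic O-alkylation of a phenol with a tertiary propargyl chloride; only the single free OH can react.

Step 3
Reactants: 3 2-[(2-methylbut-3-yn-2-yl)oxy]-4,6-bis(triisopropylsilyloxy)benzaldehyde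
Product: 5 2-hydroxy-3-(3-methylbut-2-en-1-yl)-4,6-bis(triisopropylsilyloxy)benzaldehyde, via aryl 1,1-dimethylallyl ether 4 (not isolated)
Conditions: H2 (1 atm), Lindlar catalyst, quinoline, toluene, rt; filter; then 110 °C
Reagents that add atoms: none
Why: Lindlar semi-hydrogenation followed by aromatic Claisen rearrangement; the [3,3] shift should deliver the allyl terminus to the only free ortho carbon, giving the linear prenyl group next to the oxygen that later becomes O1.

Step 4
Reactants: 5 2-hydroxy-3-(3-methylbut-2-en-1-yl)-4,6-bis(triisopropylsilyloxy)benzaldehyde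
Product: 6 (E)-3-[2-hydroxy-3-(3-methylbut-2-en-1-yl)-4,6-bis(triisopropylsilyloxy)phenyl]prop-2-enal
Conditions: Ph3P=CHCHO, toluene, 90 °C
Reagents that add atoms: (triphenylphosphoranylidene)acetaldehyde, O=CC=P(c1ccccc1)(c1ccccc1)c1ccccc1
Why: Wittig olefination with a stabilised ylide should give the E-enal and supplies the carbons that become C3 and C2.

Step 5
Reactants: 6 (E)-3-[2-hydroxy-3-(3-methylbut-2-en-1-yl)-4,6-bis(triisopropylsilyloxy)phenyl]prop-2-enal
Product: 7 8-(3-methylbut-2-en-1-yl)-5,7-bis(triisopropylsilyloxy)chroman-2-ol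
Conditions: Hantzsch ester, Bn2NH·TFA (cat.), THF, rt
Reagents that add atoms: none
Why: Iminium-catalysed transfer hydrogenation reduces only the conjugated C=C (the prenyl alkene is not activated), and the saturated aldehyde should close onto the ortho phenol to the six-membered hemiacetal (C ring, O1–C2 bond).

Step 6
Reactants: 7 8-(3-methylbut-2-en-1-yl)-5,7-bis(triisopropylsilyloxy)chroman-2-ol
Product: 9 (3S)-8-(3-methylbut-2-en-1-yl)-5,7-bis(triisopropylsilyloxy)chroman-2,3-diol, via 3-anilinooxy lactol 8 (not isolated)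
Conditions: PhNO (slow addition), D-proline (cat.), CHCl3, 4 °C; then Zn, AcOH, EtOH, 0 °C to rt
Reagents that add atoms: nitrosobenzene, O=Nc1ccccc1 (its O stays as the 3-OH oxygen of 9)
Why: Proline-catalysed α-aminoxylation of the open aldehyde tautomer followed by reductive N–O cleavage; the carboxylic acid of D-proline directs the nitroso oxygen to one enamine face by hydrogen bonding, which should set C3 as S (L-proline gives the R series).

Step 7
Reactants: 9 (3S)-8-(3-methylbut-2-en-1-yl)-5,7-bis(triisopropylsilyloxy)chroman-2,3-diol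
Product: 10 (3S)-8-(3-methylbut-2-en-1-yl)-5,7-bis(triisopropylsilyloxy)chroman-2,3-diyl bis(2,2-dimethylpropanoate)
Conditions: PivCl, pyridine, DMAP (cat.), CH2Cl2, 0 °C to rt
Reagents that add atoms: pivaloyl chloride, CC(C)(C)C(=O)Cl
Why: Esterification of both hydroxyls installs the leaving group at C2 and the participating group at C3 without touching C3.

Step 8
Reactants: 11 4-bromobenzene-1,2-diol
Product: 12 4-bromo-1,2-bis(tert-butyldimethylsilyloxy)benzene
Conditions: TBSCl, imidazole, DMF, rt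
Reagents that add atoms: tert-butylchlorodimethylsilane, CC(C)(C)[Si](C)(C)Cl
Why: Standard silylation of both catechol hydroxyls; the bromine sits para to one oxygen and meta to the other, which fixes the 3,4-dioxygenation pattern of the B ring.

Step 9
Reactants: 10 (3S)-8-(3-methylbut-2-en-1-yl)-5,7-bis(triisopropylsilyloxy)chroman-2,3-diyl bis(2,2-dimethylpropanoate); 12 4-bromo-1,2-bis(tert-butyldimethylsilyloxy)benzene
Product: 16 (2R,3S)-2-[3,4-bis(tert-butyldimethylsilyloxy)phenyl]-8-(3-methylbut-2-en-1-yl)-5,7-bis(triisopropylsilyloxy)chroman-3-yl pivalate, via aryllithium 13 (not isolated), via diarylzinc 14 (not isolated), via 2-bromochroman-3-yl pivalate 15 (not isolated)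
Conditions: 10, TMSBr, ZnBr2 (cat.), 2-methyl-2-butene (HBr scavenger), CH2Cl2, 0 °C, evaporate; separately 12, n-BuLi, toluene/n-Bu2O, −20 °C, then ZnBr2·LiBr, 0 °C; combine, toluene/n-Bu2O, 85 °C
Reagents that add atoms: bromotrimethylsilane, C[Si](C)(C)Br (Br of 15); n-butyllithium, [Li]CCCC (Li of 13); zinc bromide, [Zn+2].[Br-].[Br-] (Zn of 14); none of these atoms remains in 16
Why: TMSBr exchanges the C2 pivalate for bromide (15); zinc-assisted loss of bromide gives the O1=C2 oxocarbenium, which the carbonyl oxygen of the C3 pivalate captures as a cis-fused 2-tert-butyl-1,3-dioxolan-2-ylium, and diarylzinc 14 then transfers its aryl group to C2. The closest known reaction is the transition-metal-free, neighbouring-group-directed C-arylation of 2-O-pivaloyl pyranosyl bromides with arylzinc reagents to 1,2-trans C-aryl glycosides. No ring of the target is closed; the only ring formed is the temporary five-membered acyloxonium (5-exo attack of the ester oxygen on C2), which is opened again in the same step. The new C2 centre is controlled by C3 (S): the bridge occupies the face of the C3–O bond, so the aryl group should enter anti and give 2,3-trans (2R) whichever C2 epimer of 15 ionises. The step needs attack at C2 and not at the acyloxonium carbon (shielded by tert-butyl), substitution and not loss of H-3 to the enol pivalate (weakly basic zinc reagent, weakly coordinating solvent), and no Friedel–Crafts attack by another A ring (C6 lies between two OTIPS groups).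

Step 10
Reactants: 16 (2R,3S)-2-[3,4-bis(tert-butyldimethylsilyloxy)phenyl]-8-(3-methylbut-2-en-1-yl)-5,7-bis(triisopropylsilyloxy)chroman-3-yl pivalate
Product: 17 (2R,3S)-2-[3,4-bis(tert-butyldimethylsilyloxy)phenyl]-8-(3-methylbut-2-en-1-yl)-5,7-bis(triisopropylsilyloxy)chroman-3-ol
Conditions: DIBAL, CH2Cl2, −78 to 0 °C; Rochelle salt work-up
Reagents that add atoms: none
Why: Reductive cleavage of the hindered ester frees the 3-OH without base, so neither stereocentre nor the aryl silyl ethers should be affected.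

Step 11
Reactants: 17 (2R,3S)-2-[3,4-bis(tert-butyldimethylsilyloxy)phenyl]-8-(3-methylbut-2-en-1-yl)-5,7-bis(triisopropylsilyloxy)chroman-3-ol
Product: 18 8-prenylcatechin, (2R,3S)-2-(3,4-dihydroxyphenyl)-8-(3-methylbut-2-en-1-yl)chroman-3,5,7-triol
Conditions: TBAF/AcOH (1:1), degassed THF, 0 °C, argon
Reagents that add atoms: none
Why: Acetic-acid-buffered fluoride desilylation should remove all four aryl silyl ethers without acid (no prenyl cyclisation onto the 7-OH) and without free phenoxide (no C2 epimerisation or oxidation).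

**Compound list**
1 | 2,4,6-trihydroxybenzaldehyde | O=Cc1c(O)cc(O)cc1O | starting material
2 | 2-hydroxy-4,6-bis(triisopropylsilyloxy)benzaldehyde | O=Cc1c(O)cc(O[Si](C(C)C)(C(C)C)C(C)C)cc1O[Si](C(C)C)(C(C)C)C(C)C | intermediate
3 | 2-[(2-methylbut-3-yn-2-yl)oxy]-4,6-bis(triisopropylsilyloxy)benzaldehyde | O=Cc1c(OC(C)(C)C#C)cc(O[Si](C(C)C)(C(C)C)C(C)C)cc1O[Si](C(C)C)(C(C)C)C(C)C | intermediate
4 | 2-[(2-methylbut-3-en-2-yl)oxy]-4,6-bis(triisopropylsilyloxy)benzaldehyde (not isolated) | O=Cc1c(OC(C)(C)C=C)cc(O[Si](C(C)C)(C(C)C)C(C)C)cc1O[Si](C(C)C)(C(C)C)C(C)C | intermediate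
5 | 2-hydroxy-3-(3-methylbut-2-en-1-yl)-4,6-bis(triisopropylsilyloxy)benzaldehyde | O=Cc1c(O)c(CC=C(C)C)c(O[Si](C(C)C)(C(C)C)C(C)C)cc1O[Si](C(C)C)(C(C)C)C(C)C | intermediate
6 | (E)-3-[2-hydroxy-3-(3-methylbut-2-en-1-yl)-4,6-bis(triisopropylsilyloxy)phenyl]prop-2-enal | O=C/C=C/c1c(O)c(CC=C(C)C)c(O[Si](C(C)C)(C(C)C)C(C)C)cc1O[Si](C(C)C)(C(C)C)C(C)C | intermediate
7 | 8-(3-methylbut-2-en-1-yl)-5,7-bis(triisopropylsilyloxy)chroman-2-ol (C2 epimers) | CC(C)=CCc1c(O[Si](C(C)C)(C(C)C)C(C)C)cc(O[Si](C(C)C)(C(C)C)C(C)C)c2c1OC(O)CC2 | intermediate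
8 | (3S)-8-(3-methylbut-2-en-1-yl)-3-[(phenylamino)oxy]-5,7-bis(triisopropylsilyloxy)chroman-2-ol (not isolated) | CC(C)=CCc1c(O[Si](C(C)C)(C(C)C)C(C)C)cc(O[Si](C(C)C)(C(C)C)C(C)C)c2c1OC(O)[C@@H](ONc1ccccc1)C2 | intermediate
9 | (3S)-8-(3-methylbut-2-en-1-yl)-5,7-bis(triisopropylsilyloxy)chroman-2,3-diol (C2 epimers) | CC(C)=CCc1c(O[Si](C(C)C)(C(C)C)C(C)C)cc(O[Si](C(C)C)(C(C)C)C(C)C)c2c1OC(O)[C@@H](O)C2 | intermediate
10 | (3S)-8-(3-methylbut-2-en-1-yl)-5,7-bis(triisopropylsilyloxy)chroman-2,3-diyl bis(2,2-dimethylpropanoate) (C2 epimers) | CC(C)=CCc1c(O[Si](C(C)C)(C(C)C)C(C)C)cc(O[Si](C(C)C)(C(C)C)C(C)C)c2c1OC(OC(=O)C(C)(C)C)[C@@H](OC(=O)C(C)(C)C)C2 | intermediate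
11 | 4-bromobenzene-1,2-diol | Oc1ccc(Br)cc1O | starting material
12 | 4-bromo-1,2-bis(tert-butyldimethylsilyloxy)benzene | Brc1ccc(O[Si](C)(C)C(C)(C)C)c(O[Si](C)(C)C(C)(C)C)c1 | intermediate
13 | [3,4-bis(tert-butyldimethylsilyloxy)phenyl]lithium (not isolated) | [Li]c1ccc(O[Si](C)(C)C(C)(C)C)c(O[Si](C)(C)C(C)(C)C)c1 | intermediate
14 | bis[3,4-bis(tert-butyldimethylsilyloxy)phenyl]zinc (not isolated) | CC(C)(C)[Si](C)(C)Oc1ccc([Zn]c2ccc(O[Si](C)(C)C(C)(C)C)c(O[Si](C)(C)C(C)(C)C)c2)cc1O[Si](C)(C)C(C)(C)C | intermediate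
15 | (3S)-2-bromo-8-(3-methylbut-2-en-1-yl)-5,7-bis(triisopropylsilyloxy)chroman-3-yl pivalate (C2 epimers, not isolated) | CC(C)=CCc1c(O[Si](C(C)C)(C(C)C)C(C)C)cc(O[Si](C(C)C)(C(C)C)C(C)C)c2c1OC(Br)[C@@H](OC(=O)C(C)(C)C)C2 | intermediate
16 | (2R,3S)-2-[3,4-bis(tert-butyldimethylsilyloxy)phenyl]-8-(3-methylbut-2-en-1-yl)-5,7-bis(triisopropylsilyloxy)chroman-3-yl pivalate | CC(C)=CCc1c(O[Si](C(C)C)(C(C)C)C(C)C)cc(O[Si](C(C)C)(C(C)C)C(C)C)c2c1O[C@H](c1ccc(O[Si](C)(C)C(C)(C)C)c(O[Si](C)(C)C(C)(C)C)c1)[C@@H](OC(=O)C(C)(C)C)C2 | intermediate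
17 | (2R,3S)-2-[3,4-bis(tert-butyldimethylsilyloxy)phenyl]-8-(3-methylbut-2-en-1-yl)-5,7-bis(triisopropylsilyloxy)chroman-3-ol | CC(C)=CCc1c(O[Si](C(C)C)(C(C)C)C(C)C)cc(O[Si](C(C)C)(C(C)C)C(C)C)c2c1O[C@H](c1ccc(O[Si](C)(C)C(C)(C)C)c(O[Si](C)(C)C(C)(C)C)c1)[C@@H](O)C2 | intermediate
18 | 8-prenylcatechin, (2R,3S)-2-(3,4-dihydroxyphenyl)-8-(3-methylbut-2-en-1-yl)chroman-3,5,7-triol | CC(C)=CCc1c(O)cc(O)c2c1O[C@H](c1ccc(O)c(O)c1)[C@@H](O)C2 | target

**Step count**
Total: 11 steps. Longest linear sequence: 10 steps (steps 1–7 and 9–11, from 1).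

**Steps most likely to fail**

Step 9. The aryl group may be transferred to the acyloxonium carbon instead of C2, the cation may lose H-3 to give the enol pivalate, or the bromide may decompose before it ionises, and facial control is lost if the unbridged oxocarbenium is intercepted. The fallback sets out from 9 and comes back at 17, using the established open-chain route to trans-flavan-3-ols. Compound 12 is converted with magnesium in THF into [3,4-bis(tert-butyldimethylsilyloxy)phenyl]magnesium bromide F1, and an excess of it is added to 9 at −40 to 0 °C; the open hydroxy-aldehyde tautomer should give (2S)-1-[3,4-bis(tert-butyldimethylsilyloxy)phenyl]-3-[2-hydroxy-3-(3-methylbut-2-en-1-yl)-4,6-bis(triisopropylsilyloxy)phenyl]propane-1,2-diol F2, whose C1 configuration need not be controlled. Triethyl orthoformate with catalytic PPTS in 1,2-dichloroethane (rt to 60 °C) forms the cyclic orthoformate, which ionises at the benzylic carbon; the phenol then closes the O1–C2 bond anti to the C3–O bridge to give (2R,3S)-2-[3,4-bis(tert-butyldimethylsilyloxy)phenyl]-8-(3-methylbut-2-en-1-yl)-5,7-bis(triisopropylsilyloxy)chroman-3-yl formate F3. KHCO3 in MeOH/THF at 0 °C removes the formate and gives 17.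

Step 6. Enamine formation from the mostly ring-closed hemiacetal may be slow, so that nitrosobenzene is lost to dimerisation or to an ene reaction with the prenyl group, and the α-oxy aldehyde may enolise and erode C3 before N–O cleavage. The fallback sets out from 7 and comes back at 9, replacing enamine catalysis by reagent-controlled enolate oxidation at the lactone level. Silver carbonate on Celite in toluene at 80 °C oxidises 7 to 8-(3-methylbut-2-en-1-yl)-5,7-bis(triisopropylsilyloxy)chroman-2-one F4. Its potassium enolate (KHMDS, THF, −78 °C) is hydroxylated with the enantiomer of (camphorsulfonyl)oxaziridine that gives the S series, to (3S)-3-hydroxy-8-(3-methylbut-2-en-1-yl)-5,7-bis(triisopropylsilyloxy)chroman-2-one F5. DIBAL at −78 °C reduces the aryl lactone to the hemiacetal 9.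

Step 4. The aldehyde is electron-rich and flanked by two ortho substituents, so olefination may be sluggish, and the product enal may be homologated again by the ylide. The fallback sets out from 5 and comes back at 7, building the C ring by cycloaddition instead of olefination. NaBH4 in THF/MeOH at 0 °C gives 2-(hydroxymethyl)-6-(3-methylbut-2-en-1-yl)-3,5-bis(triisopropylsilyloxy)phenol F6. Heating in ethyl vinyl ether (sealed tube, 100–120 °C) dehydrates it to 6-methylidene-2-(3-methylbut-2-en-1-yl)-3,5-bis(triisopropylsilyloxy)cyclohexa-2,4-dien-1-one F7, which is trapped in an inverse-demand hetero-Diels–Alder reaction as 2-ethoxy-8-(3-methylbut-2-en-1-yl)-5,7-bis(triisopropylsilyloxy)chroman F8. PPTS in aqueous acetone at 40 °C hydrolyses the acetal to 7.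

Further compounds
F1 | step 9 | [3,4-bis(tert-butyldimethylsilyloxy)phenyl]magnesium bromide | Br[Mg]c1ccc(O[Si](C)(C)C(C)(C)C)c(O[Si](C)(C)C(C)(C)C)c1
F2 | step 9 | (2S)-1-[3,4-bis(tert-butyldimethylsilyloxy)phenyl]-3-[2-hydroxy-3-(3-methylbut-2-en-1-yl)-4,6-bis(triisopropylsilyloxy)phenyl]propane-1,2-diol | OC(c1ccc(O[Si](C)(C)C(C)(C)C)c(O[Si](C)(C)C(C)(C)C)c1)[C@@H](O)Cc1c(O)c(CC=C(C)C)c(O[Si](C(C)C)(C(C)C)C(C)C)cc1O[Si](C(C)C)(C(C)C)C(C)C
F3 | step 9 | (2R,3S)-2-[3,4-bis(tert-butyldimethylsilyloxy)phenyl]-8-(3-methylbut-2-en-1-yl)-5,7-bis(triisopropylsilyloxy)chroman-3-yl formate | CC(C)=CCc1c(O[Si](C(C)C)(C(C)C)C(C)C)cc(O[Si](C(C)C)(C(C)C)C(C)C)c2c1O[C@H](c1ccc(O[Si](C)(C)C(C)(C)C)c(O[Si](C)(C)C(C)(C)C)c1)[C@@H](OC=O)C2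
F4 | step 6 | 8-(3-methylbut-2-en-1-yl)-5,7-bis(triisopropylsilyloxy)chroman-2-one | CC(C)=CCc1c(O[Si](C(C)C)(C(C)C)C(C)C)cc(O[Si](C(C)C)(C(C)C)C(C)C)c2c1OC(=O)CC2
F5 | step 6 | (3S)-3-hydroxy-8-(3-methylbut-2-en-1-yl)-5,7-bis(triisopropylsilyloxy)chroman-2-one | CC(C)=CCc1c(O[Si](C(C)C)(C(C)C)C(C)C)cc(O[Si](C(C)C)(C(C)C)C(C)C)c2c1OC(=O)[C@@H](O)C2
F6 | step 4 | 2-(hydroxymethyl)-6-(3-methylbut-2-en-1-yl)-3,5-bis(triisopropylsilyloxy)phenol | OCc1c(O)c(CC=C(C)C)c(O[Si](C(C)C)(C(C)C)C(C)C)cc1O[Si](C(C)C)(C(C)C)C(C)C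
F7 | step 4 | 6-methylidene-2-(3-methylbut-2-en-1-yl)-3,5-bis(triisopropylsilyloxy)cyclohexa-2,4-dien-1-one | C=C1C(=O)C(CC=C(C)C)=C(O[Si](C(C)C)(C(C)C)C(C)C)C=C1O[Si](C(C)C)(C(C)C)C(C)C
F8 | step 4 | 2-ethoxy-8-(3-methylbut-2-en-1-yl)-5,7-bis(triisopropylsilyloxy)chroman | CC(C)=CCc1c(O[Si](C(C)C)(C(C)C)C(C)C)cc(O[Si](C(C)C)(C(C)C)C(C)C)c2c1OC(OCC)CC2
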